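I wanted to know how the rate of making product in the new flask answers to more partner and more free catalyst at the moment 30 % of the starting material is converted.

- apparent order in partner when 30 % of the starting material are converted (percent change of the rate of making product for one percent more partner charged)
- apparent order in free catalyst when 30 % of the starting material are converted (percent change of the rate of making product for one percent more free catalyst charged)
- factor on the rate of making product when 30 % of the starting material are converted if partner is charged twice over

all flasks: free catalyst 0.5 mol%
- Friday's: starting material 0.42 M; partner 1 equiv; run made earlier
- Wednesday's: starting material 1.7 M; partner 1 equiv; run made earlier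
- flask: starting material 0.85 M; partner 1.00 equiv

- Friday's (time / min: product / %): 1.33: 2; 4.00: 7; 6.00: 7; 10.0: 13; 15.0: 22; 20.0: 28
- Wednesday's (time / min: product / %): 1.33: 6; 2.50: 9; 4.00: 13; 6.00: 21; 10.0: 30; 20.0: 59

(readings scatter by 1.5 percentage points)

- the analysis behind the earlier runs scatters by 1.5 percentage points, standard deviation

I read the runs by time per turnover. Friday's run converted 28 % of its charge in 20.0 min at 0.5 mol%, so each catalyst charged took 0.357 min per product. Wednesday's run converted 30 % in 10.0 min at the same loading, which gave 0.167 min. That reading carried on: held to 20.0 min, it gave 60.0 %, and Wednesday's run read 59 %.

The strength rose by a factor of 4.05 between the runs, but the time fell by a factor of 2.14. The new flask's 0.85 M lay close to the geometric middle of the two charges, so I took the geometric mean, 0.244 min, as its round time: the loading times the elapsed time over the fraction of the charge converted, the inverse of the turnover frequency.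

The new flask held twice the charge of Friday's run, and I expected it to pass 30 % at 14.6 min. Friday's run stood at 28 % after 20.0 min, and the round time read from it was longer than the one I gave the new flask. My reckoning gave no orders, since both runs moved partner, starting material and catalyst together.

The forecast gave 0.2 in partner, 1.4 in free catalyst and a factor of 1.15 on doubling partner, with the remark: “Partner order could be positive if offset by starting-material inhibition”.

The flask gave 0.31, 1.0 and 0.934. One percent more partner raised the rate, yet twice the partner lowered it, where the forecast stood above one.

    starting material + free catalyst → catalyst intermediate A (k = 33.0 M⁻¹ min⁻¹)
    partner + catalyst intermediate A ⇌ catalyst intermediate B (K = 0.620 M⁻¹, k = 15.0 M⁻¹ min⁻¹)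
    catalyst intermediate B → catalyst intermediate C (k = 620 min⁻¹)
    catalyst intermediate C → free catalyst + product (k = 43.0 min⁻¹)
    partner + free catalyst ⇌ idle complex, settled at all times (K = 2.00 M⁻¹)

The flask passed 30 % at 13.4 min, so its round time was 0.224 min, shorter than my 0.244 min. From 1.50 min to 15.0 min, partner fell from 96.3 % to 67.1 % of its charge while the step of partner with catalyst intermediate A ran, half of its turnover up to 15.0 min done by 7.05 min; catalyst intermediate A, the largest form of the catalyst at 15.0 min, rose from 40.8 % to 46.7 % of the catalyst charged, and the idle complex eased from 29.3 % to 23.3 %. By 150 min, product stood at 99.5 % of the starting material charged, and the idle complex had shrunk to 0.358 % of the catalyst charged.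

(All runs are simulated for substances that don't exist; noise was put on by code.)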